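**Retrosynthetic overview**

- Numbering: carbons C1–C22 follow the target SMILES (oxygens skipped); ring A is the hydroquinone C17–C22 and ring B is C6–C11 with ketones at C7 and C10. The route rests on the C6–C11 bond, through which ring B is cis-fused to the indane ring C6/C11/C22/C17/C16.
- Key disconnection: C6–C7 and C10–C11 by [4+2] addition of 2,5-bis(trimethylsilyloxy)furan across C6=C11 of a 2-substituted 4,7-dimethoxyinden-1-one, then opening of the oxygen bridge to the C7,C10-enedione.
- Later disconnections: C11–C12 (enolate allylation with a Z-iodoalkenyl bromide), C4–C8 (intramolecular Michael addition of a C2 methyl ketone to the enedione, C1 added afterwards by methylenation), C15–C16 (alkenyllithium onto the C16 ketone), C16–O (radical deoxygenation), the two O-methyl groups.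
- Ring order: ring A and the indane ring (purchased), then ring B, then the cyclopentanone C4/C5/C6/C7/C8, then the cyclohexene C6/C11/C12/C13/C15/C16.

Key step: step 6

Remark: the C6 side chain is carried through the key step as a ketal-masked 3-oxobutyl group, not as a prenyl group. A concerted ene closure of a prenyl group onto C8=C9 would place the isopropenyl group cis to C9 (the C4 epimer of the target), whereas a C4 acetyl group can be equilibrated to the required position trans to C9 before it is methylenated.

**Route**

Step 1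
Reactants: 1 succinic anhydride
Product: 2 2,5-bis(trimethylsilyloxy)furan
Conditions: Me3SiCl (2.4 equiv), Et3N (2.4 equiv), ZnCl2 (5 mol %), MeCN, 80 °C; distillation
Reagents that add atoms: chlorotrimethylsilane, C[Si](C)(C)Cl
Why: Double O-silylation of the anhydride bis-enol under ZnCl2 catalysis (silyl ketene acetal formation) is the established way to this diene, which is distilled and kept cold under argon.

Step 2
Reactants: 3 prop-2-yn-1-ol
Product: 5 (Z)-3-iodo-2-methylprop-2-en-1-ol, via alkenylmagnesium alkoxide 4 (not isolated)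
Conditions: MeMgBr (2.5 equiv), CuI (10 mol %), THF, −10 → 25 °C; then I2, −78 → 0 °C
Reagents that add atoms: methylmagnesium bromide, C[Mg]Br; iodine, II
Why: Copper-catalysed anti-carbomagnesiation of the magnesium propargyl alkoxide puts the methyl group on the internal carbon and magnesium cis to the CH2O group in a chelate, and iodinolysis with retention gives the Z-iodoalkene that later allows C12 and C16 to be cis on C13=C15.

Step 3
Reactants: 5 (Z)-3-iodo-2-methylprop-2-en-1-ol
Product: 6 (Z)-3-bromo-1-iodo-2-methylprop-1-ene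
Conditions: CBr4, PPh3, CH2Cl2, 0 °C
Reagents that add atoms: tetrabromomethane, BrC(Br)(Br)Br
Why: The Appel reaction converts the primary allylic alcohol into the bromide without touching the alkenyl iodide or its geometry.

Step 4
Reactants: 7 4,7-dimethoxyindan-1-one; 8 2-(2-bromoethyl)-2-methyl-1,3-dioxolane
Product: 10 4,7-dimethoxy-2-[2-(2-methyl-1,3-dioxolan-2-yl)ethyl]indan-1-one, via lithium enolate 9 (not isolated)
Conditions: LiN(iPr)2, THF, −78 °C; then 8, NaI (10 mol %), DMPU, −78 → 25 °C
Reagents that add atoms: none
Why: Kinetic enolate alkylation (SN2, iodide-assisted) attaches the masked 3-oxobutyl chain (C5, C4, C2, C3) to C6, and the new stereocentre does not matter because C6 becomes trigonal in the next step.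

Step 5
Reactants: 10 4,7-dimethoxy-2-[2-(2-methyl-1,3-dioxolan-2-yl)ethyl]indan-1-one
Product: 14 4,7-dimethoxy-2-[2-(2-methyl-1,3-dioxolan-2-yl)ethyl]inden-1-one, via lithium enolate 11 (not isolated), via selenide 12 (not isolated), via selenoxide 13 (not isolated)
Conditions: LiN(iPr)2, THF, −78 °C; PhSeBr; then H2O2, pyridine, CH2Cl2, 0 → 25 °C; used at once
Reagents that add atoms: none
Why: α-Selenenylation and selenoxide syn-elimination (Reich dehydrogenation) should take the cis benzylic ring hydrogen at C11 in preference to the unactivated side-chain hydrogens, giving the endocyclic C6=C11 enone, which is not stored.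

Step 6
Reactants: 14 4,7-dimethoxy-2-[2-(2-methyl-1,3-dioxolan-2-yl)ethyl]inden-1-one; 2 2,5-bis(trimethylsilyloxy)furan
Product: 16 (4aR,9aS)-5,8-dimethoxy-9a-[2-(2-methyl-1,3-dioxolan-2-yl)ethyl]-4a,9a-dihydrofluorene-1,4,9-trione, via oxanorbornene adduct 15 (not isolated)
Conditions: 2 (1.5 equiv, slow addition), 3,3-diphenyl-1-(2-methylphenyl)tetrahydro-1H,3H-pyrrolo[1,2-c][1,3,2]oxazaborole·HNTf2 (20 mol %, antipode giving the (4aR,9aS)-trione), CH2Cl2, −78 °C; then AcOH/THF/H2O, 0 °C
Reagents that add atoms: none
Why: Proposed new method: the boron Lewis acid binds the C16 carbonyl of 14 and the s-cis-locked, electron-rich furan 2 should add in a concerted but asynchronous [4+2] cycloaddition, its oxygenated termini bonding to C11 and C6; the closest known reaction types are the thermal Diels–Alder reactions of 2,5-bis(silyloxy)furans with enones and quinones and the oxazaborolidinium-catalysed Diels–Alder reactions of cyclic enones and quinones with silyloxy dienes. Ring B is closed as the six-membered ring of the cycloadduct (C6–C7 and C10–C11 formed suprafacially on one face of C6=C11), and aqueous acetic acid then collapses the two bridgehead silyl ketals of 15 to the C7,C10-enedione with loss of hexamethyldisiloxane. C6 and C11 become cis because both bonds form on the same face of the ring-locked alkene, and their absolute configuration (C6 S, C11 R) is set by the catalyst, which has to expose the face on which C6 and C11 are both Re; the bridgehead centres and the endo/exo question vanish on opening. The only selectivity required is therefore enantiofacial, since the diene is symmetrical and the quaternary C6 prevents tautomerisation of ring B to a hydroquinone. The catalyst antipode that leads to 16 is assigned by a test reaction, whose sense of induction has to be confirmed on a crystalline derivative, and 2 is added slowly at −78 °C to keep silyl transfer to the triflimide anion from opening a racemic silyl-cation pathway.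

Step 7
Reactants: 16 (4aR,9aS)-5,8-dimethoxy-9a-[2-(2-methyl-1,3-dioxolan-2-yl)ethyl]-4a,9a-dihydrofluorene-1,4,9-trione; 6 (Z)-3-bromo-1-iodo-2-methylprop-1-ene
Product: 17 (4aR,9aS)-4a-[(Z)-3-iodo-2-methylprop-2-en-1-yl]-5,8-dimethoxy-9a-[2-(2-methyl-1,3-dioxolan-2-yl)ethyl]-4a,9a-dihydrofluorene-1,4,9-trione
Conditions: 6 (1.5 equiv), NaH (1.1 equiv) added last, THF, 0 → 25 °C
Reagents that add atoms: none
Why: C11–H, α to the C10 ketone and benzylic, is the only acidic position, and C-allylation of its sodium enolate (enolate SN2 alkylation) can only occur on the face that keeps the five-membered ring cis-fused to ring B, so C12 is delivered cis to the C6 side chain.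

Step 8
Reactants: 17 (4aR,9aS)-4a-[(Z)-3-iodo-2-methylprop-2-en-1-yl]-5,8-dimethoxy-9a-[2-(2-methyl-1,3-dioxolan-2-yl)ethyl]-4a,9a-dihydrofluorene-1,4,9-trione
Product: 19 tetracyclic tetraketone with exo acetyl at C4 (C4S,C6S,C8R,C11R), via methyl ketone 18 (not isolated)
Conditions: pyridinium p-toluenesulfonate, acetone/H2O, 50 °C; then DBU, MeCN, 25 °C
Reagents that add atoms: water, O
Why: Acetal hydrolysis frees the methyl ketone, whose more substituted enolate adds 5-exo-trig to C8 of the enedione (intramolecular Michael addition closing the cyclopentanone C4/C5/C6/C7/C8), C8 being fixed as a bridgehead while DBU equilibrates the epimerisable C4 acetyl group to the less hindered exo position, trans to C9 and syn to the C7 carbonyl.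

Step 9
Reactants: 19 tetracyclic tetraketone with exo acetyl at C4
Product: 20 tetracyclic triketone with exo isopropenyl at C4 (C4S,C6S,C8R,C11R)
Conditions: Ph3PCH3Br, KN(SiMe3)2, THF, −78 → 0 °C
Reagents that add atoms: methyltriphenylphosphonium bromide, C[P+](c1ccccc1)(c1ccccc1)c1ccccc1.[Br-]
Why: Wittig methylenation should select the unhindered methyl ketone over the three neopentyl-type ring ketones (C7 bridging, C10 next to quaternary C11, C16 aryl) and it fixes the C4 configuration, because the isopropenyl-bearing carbon can no longer enolise.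

Step 10
Reactants: 20 tetracyclic triketone with exo isopropenyl at C4
Product: 21 C10 tert-butyldimethylsilyl enol ether (C9=C10) of 20
Conditions: t-BuMe2SiOTf, Et3N, CH2Cl2, 0 °C
Reagents that add atoms: tert-butyldimethylsilyl trifluoromethanesulfonate, CC(C)(C)[Si](C)(C)OS(=O)(=O)C(F)(F)F
Why: Soft enolisation with silyl triflate and amine masks C10, the only enolisable ketone (C7 and C16 have only quaternary, bridgehead or aryl α-carbons), as its silyl enol ether, so that it cannot act as the nearer electrophile in the next step.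

Step 11
Reactants: 21 C10 tert-butyldimethylsilyl enol ether of 20
Product: 23 pentacyclic C16 bridgehead carbinol (C4S,C6R,C8S,C11R,C16S), via alkenyllithium 22 (not isolated)
Conditions: t-BuLi (2.1 equiv), THF, −78 °C; then H2O
Reagents that add atoms: none
Why: Iodine–lithium exchange outruns carbonyl addition at −78 °C and the Z-alkenyllithium can only reach the C16 ketone (C10 is masked and C7 lies anti to C12 across C6–C11), so intramolecular 1,2-addition (anionic cyclization) closes the cyclohexene and sets C16 by ring constraint.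

Step 12
Reactants: 23 pentacyclic C16 bridgehead carbinol
Product: 26 C16 O-alkyl S-methyl dithiocarbonate of 23, via potassium alkoxide 24 (not isolated), via potassium xanthate 25 (not isolated)
Conditions: KH, THF, 0 °C; CS2; then MeI, 25 °C
Reagents that add atoms: carbon disulfide, S=C=S; iodomethane, CI
Why: Xanthate formation from the potassium alkoxide is safe here, because a retro-aldol cleavage would need an enolate at the C6 bridgehead and the bridgehead xanthate has no syn β-hydrogen for a Chugaev elimination.

Step 13
Reactants: 26 C16 O-alkyl S-methyl dithiocarbonate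
Product: 27 C16-deoxy pentacyclic silyl enol ether (C4S,C6S,C8S,C11R,C16R)
Conditions: Bu3SnH, azobisisobutyronitrile (10 mol %), toluene, 110 °C
Reagents that add atoms: none
Why: Barton–McCombie deoxygenation goes through the C16 bridgehead radical, which can only take hydrogen from the stannane on its outer face, so the C16–H configuration follows from the ring system, whereas an ionic reduction is excluded because a bridgehead cation cannot conjugate with ring A or the alkene.

Step 14
Reactants: 27 C16-deoxy pentacyclic silyl enol ether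
Product: 28 O,O-dimethyl ether of the target (C4S,C6S,C8R,C11R,C16R)
Conditions: 1 M HCl, THF, 25 °C
Reagents that add atoms: none
Why: Mild acid hydrolysis of the silyl enol ether returns the C10 ketone with protonation at C9, a methylene that carries no stereochemistry.

Step 15
Reactants: 28 O,O-dimethyl ether of the target
Product: 30 target hydroquinone CNP0287617.1, via quinone 29 (not isolated)
Conditions: (NH4)2Ce(NO3)6, MeCN/H2O, 0 °C; then aqueous Na2S2O4, 25 °C
Reagents that add atoms: water, O
Why: Oxidative demethylation of the 1,4-dimethoxyarene by tetravalent cerium gives the quinone and dithionite reduces it to the hydroquinone, a two-stage demethylation that should spare both alkenes and both ketones, which a boron tribromide cleavage would endanger.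

**Compound list**

1 | succinic anhydride | O=C1CCC(=O)O1 | starting material
2 | 2,5-bis(trimethylsilyloxy)furan | C[Si](C)(C)Oc1ccc(O[Si](C)(C)C)o1 | intermediate
3 | prop-2-yn-1-ol | C#CCO | starting material
4 | (Z)-alkenylmagnesium bromide alkoxide, BrMgOCH2C(CH3)=CHMgBr, Mg cis to CH2O | Br[Mg]OC/C(C)=C\[Mg]Br | intermediate (not isolated)
5 | (Z)-3-iodo-2-methylprop-2-en-1-ol | OC/C(C)=C\I | intermediate
6 | (Z)-3-bromo-1-iodo-2-methylprop-1-ene | BrC/C(C)=C\I | intermediate
7 | 4,7-dimethoxyindan-1-one | COc1ccc(OC)c2c1CCC2=O | starting material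
8 | 2-(2-bromoethyl)-2-methyl-1,3-dioxolane | CC1(CCBr)OCCO1 | starting material
9 | lithium enolate of 7 | COc1ccc(OC)c2c1CC=C2O[Li] | intermediate (not isolated)
10 | 4,7-dimethoxy-2-[2-(2-methyl-1,3-dioxolan-2-yl)ethyl]indan-1-one (racemic) | COc1ccc(OC)c2c1CC(CCC1(C)OCCO1)C2=O | intermediate
11 | lithium enolate of 10 | COc1ccc(OC)c2c1CC(CCC1(C)OCCO1)=C2O[Li] | intermediate (not isolated)
12 | 2-(phenylselanyl) derivative of 10 (racemic) | COc1ccc(OC)c2c1CC(CCC1(C)OCCO1)([Se]c1ccccc1)C2=O | intermediate (not isolated)
13 | selenoxide of 12 (mixture of isomers) | COc1ccc(OC)c2c1CC(CCC1(C)OCCO1)([Se](=O)c1ccccc1)C2=O | intermediate (not isolated)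
14 | 4,7-dimethoxy-2-[2-(2-methyl-1,3-dioxolan-2-yl)ethyl]inden-1-one | COc1ccc(OC)c2c1C=C(CCC1(C)OCCO1)C2=O | intermediate (key-step precursor)
15 | endo [4+2] adduct: 7-oxanorbornene with trimethylsilyloxy groups on both bridgeheads (C7, C10), C8=C9 alkene, fused at C6–C11 to the 4,7-dimethoxyindanone; C6 side chain and C11–H syn to the oxygen bridge (C6 R, C11 R) | CC1(OCCO1)CC[C@]23C(=O)c4c(OC)ccc(OC)c4[C@H]2[C@@]5(O[Si](C)(C)C)C=C[C@]3(O[Si](C)(C)C)O5 | intermediate (not isolated)
16 | (4aR,9aS)-5,8-dimethoxy-9a-[2-(2-methyl-1,3-dioxolan-2-yl)ethyl]-4a,9a-dihydrofluorene-1,4,9-trione (C6 S, C11 R; cis ring fusion) | CC1(OCCO1)CC[C@@]12C(=O)C=CC(=O)[C@@H]1c1c(OC)ccc(OC)c1C2=O | intermediate (key-step product)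
17 | (4aR,9aS)-4a-[(Z)-3-iodo-2-methylprop-2-en-1-yl]-5,8-dimethoxy-9a-[2-(2-methyl-1,3-dioxolan-2-yl)ethyl]-4a,9a-dihydrofluorene-1,4,9-trione | CC1(OCCO1)CC[C@@]12C(=O)C=CC(=O)[C@]1(C/C(C)=C\I)c1c(OC)ccc(OC)c1C2=O | intermediate
18 | (4aR,9aS)-4a-[(Z)-3-iodo-2-methylprop-2-en-1-yl]-5,8-dimethoxy-9a-(3-oxobutyl)-4a,9a-dihydrofluorene-1,4,9-trione | CC(=O)CC[C@@]12C(=O)C=CC(=O)[C@]1(C/C(C)=C\I)c1c(OC)ccc(OC)c1C2=O | intermediate (not isolated)
19 | tetracyclic tetraketone: ring B (ketones C7, C10) bridged by C5–C4 from C6 to C8, acetyl at C4 exo (syn to C7, trans to C9), C16 ketone, Z-iodoalkenyl chain on C11 (C4 S, C6 S, C8 R, C11 R) | CC(=O)[C@H]1C[C@@]23C(=O)[C@@H]1CC(=O)[C@]2(C/C(C)=C\I)c1c(OC)ccc(OC)c1C3=O | intermediate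
20 | as 19 with isopropenyl in place of acetyl at C4 (C4 S, C6 S, C8 R, C11 R) | C=C(C)[C@H]1C[C@@]23C(=O)[C@@H]1CC(=O)[C@]2(C/C(C)=C\I)c1c(OC)ccc(OC)c1C3=O | intermediate
21 | C10 tert-butyldimethylsilyl enol ether (C9=C10) of 20 (C4 S, C6 S, C8 S, C11 R) | C=C(C)[C@H]1C[C@@]23C(=O)[C@@H]1C=C(O[Si](C)(C)C(C)(C)C)[C@]2(C/C(C)=C\I)c1c(OC)ccc(OC)c1C3=O | intermediate
22 | Z-alkenyllithium from 21 (Li on C15) | C=C(C)[C@H]1C[C@@]23C(=O)[C@@H]1C=C(O[Si](C)(C)C(C)(C)C)[C@]2(C/C(C)=C\[Li])c1c(OC)ccc(OC)c1C3=O | intermediate (not isolated)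
23 | pentacyclic carbinol: cyclohexene C6/C11/C12/C13/C15/C16 closed, OH on bridgehead C16, C10 silyl enol ether, C7 ketone (C4 S, C6 R, C8 S, C11 R, C16 S) | C=C(C)[C@H]1C[C@@]23C(=O)[C@@H]1C=C(O[Si](C)(C)C(C)(C)C)[C@@]21CC(C)=C[C@]3(O)c2c(OC)ccc(OC)c21 | intermediate
24 | potassium alkoxide of 23 | C=C(C)[C@H]1C[C@@]23C(=O)[C@@H]1C=C(O[Si](C)(C)C(C)(C)C)[C@@]21CC(C)=C[C@]3([O-])c2c(OC)ccc(OC)c21.[K+] | intermediate (not isolated)
25 | potassium O-alkyl dithiocarbonate of 23 | C=C(C)[C@H]1C[C@@]23C(=O)[C@@H]1C=C(O[Si](C)(C)C(C)(C)C)[C@@]21CC(C)=C[C@]3(OC(=S)[S-])c2c(OC)ccc(OC)c21.[K+] | intermediate (not isolated)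
26 | C16 O-alkyl S-methyl dithiocarbonate of 23 (C4 S, C6 R, C8 S, C11 R, C16 S) | C=C(C)[C@H]1C[C@@]23C(=O)[C@@H]1C=C(O[Si](C)(C)C(C)(C)C)[C@@]21CC(C)=C[C@]3(OC(=S)SC)c2c(OC)ccc(OC)c21 | intermediate
27 | C16-deoxy pentacycle with C10 silyl enol ether (C4 S, C6 S, C8 S, C11 R, C16 R) | C=C(C)[C@H]1C[C@@]23C(=O)[C@@H]1C=C(O[Si](C)(C)C(C)(C)C)[C@@]21CC(C)=C[C@@H]3c2c(OC)ccc(OC)c21 | intermediate
28 | O,O-dimethyl ether of the target (C4 S, C6 S, C8 R, C11 R, C16 R) | C=C(C)[C@H]1C[C@@]23C(=O)[C@@H]1CC(=O)[C@@]21CC(C)=C[C@@H]3c2c(OC)ccc(OC)c21 | intermediate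
29 | ring A para-quinone of the target skeleton (C4 S, C6 S, C8 R, C11 S, C16 R) | C=C(C)[C@H]1C[C@@]23C(=O)[C@@H]1CC(=O)[C@@]21CC(C)=C[C@@H]3C2=C1C(=O)C=CC2=O | intermediate (not isolated)
30 | CNP0287617.1 (C4 S, C6 S, C8 R, C11 R, C16 R) | C=C(C)[C@H]1C[C@@]23C(=O)[C@@H]1CC(=O)[C@@]21CC(C)=C[C@@H]3c2c(O)ccc(O)c21 | target

**Step count**

Total: 15 steps. Longest linear sequence: 12 steps (steps 4–15, from 7).

**Steps most likely to fail**

Step 6. What may go wrong: a racemic background cycloaddition catalysed by silyl cations released from the diene, a stepwise conjugate addition that stops before ring closure, or ionisation of the dioxolane by the strong Lewis acid. Fallback: setting out from 14 and 2, the cycloaddition is run without catalyst in toluene at 25–60 °C, the known thermal mode of this diene, and opened with aqueous acetic acid as before. This gives racemic material, that is 16 together with its mirror image formed through the enantiomeric adduct F1. The enantiomer of 16 F2 is then removed by preparative chromatography on a chiral stationary phase (cellulose tris(3,5-dimethylphenylcarbamate)), and the route is rejoined at 16.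

Step 11. What may go wrong: addition of the alkyllithium to the C7 or C16 carbonyl before iodine–lithium exchange, or slow 1,2-addition of the alkenyllithium to the hindered, electron-rich aryl ketone so that it is only protonated on work-up. Fallback: setting out from 21, a Nozaki–Hiyama–Kishi cyclization (CrCl2 in excess, NiCl2 2 mol %, DMF/DMSO, 25–50 °C) replaces the preformed organolithium by an alkenylchromium dichloride F3. It is generated by oxidative addition to zerovalent nickel and transmetalation to trivalent chromium. This non-basic, carbonyl-tolerant nucleophile adds to C16, and aqueous work-up returns the route to 23.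

Step 13. What may go wrong: slow β-scission of the stannyl adduct radical, because the C16 bridgehead radical can neither flatten nor conjugate with ring A, so that the thiocarbonyl group is merely reduced and the C16–O bond survives. Fallback: setting out from 23, the alcohol is acylated with methyl chlorooxoacetate (Et3N, 4-dimethylaminopyridine) to the methyl oxalate F4 and saponified with one equivalent of CsOH to the cesium oxalate F5. This salt is irradiated with blue light in the presence of [Ir(dF(CF3)ppy)2(dtbbpy)]PF6 and a thiol hydrogen donor. Single-electron oxidation and loss of two molecules of CO2 generate the same C16 radical irreversibly, hydrogen transfer from the thiol gives 27, and the route continues from there.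

**Further compounds**

F1 | step 6 | enantiomer of adduct 15 | CC1(OCCO1)CC[C@@]23C(=O)c4c(OC)ccc(OC)c4[C@@H]2[C@]5(O[Si](C)(C)C)C=C[C@@]3(O[Si](C)(C)C)O5
F2 | step 6 | enantiomer of 16, (4aS,9aR) | CC1(OCCO1)CC[C@]12C(=O)C=CC(=O)[C@H]1c1c(OC)ccc(OC)c1C2=O
F3 | step 11 | Z-alkenylchromium dichloride from 21 (Cr on C15) | C=C(C)[C@H]1C[C@@]23C(=O)[C@@H]1C=C(O[Si](C)(C)C(C)(C)C)[C@]2(C/C(C)=C\[Cr](Cl)Cl)c1c(OC)ccc(OC)c1C3=O
F4 | step 13 | C16 methyl oxalate of 23 | C=C(C)[C@H]1C[C@@]23C(=O)[C@@H]1C=C(O[Si](C)(C)C(C)(C)C)[C@@]21CC(C)=C[C@]3(OC(=O)C(=O)OC)c2c(OC)ccc(OC)c21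
F5 | step 13 | C16 cesium oxalate of 23 | C=C(C)[C@H]1C[C@@]23C(=O)[C@@H]1C=C(O[Si](C)(C)C(C)(C)C)[C@@]21CC(C)=C[C@]3(OC(=O)C(=O)[O-])c2c(OC)ccc(OC)c21.[Cs+]
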